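**Plan**

- Target numbering: C1 carries OH, C2, C3 and C6 carry Br, C4 carries CH2OH, C5 carries H. The retrosynthesis first trades C5–H and the alcohol O–H for one silicon atom (a 2,1-benzoxasilole), then removes the C6 bromine, then cuts the ring bonds C1–C6 and C4–C5.
- Enabling feature: the run C1(O)–C2(Br)–C3(Br)–C4(CH2O) is a 3,4-dibromofurfuryl alcohol in disguise, and the furan oxygen ends up as the phenolic oxygen. C5 and C6 are an ethynyl group held on silicon, which is bound to the CH2O oxygen.
- Forward: 3,4-dibromofuran is formylated at C2, reduced and silylated with chloro(ethynyl)diisopropylsilane. Heating closes the benzene ring and the oxasilole ring in one cycloaddition, and acid opens the oxygen bridge to the phenol. C6 is then brominated and fluoride finally excises the silicon.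
- Isopropyl groups on silicon are chosen so that the alkynylsilyl ether survives isolation and heating, and so that the gem-dialkyl effect helps ring closure.
- Stereochemistry: the target has no stereocentre; the two bridgehead centres of the transient cycloadduct vanish on aromatisation.

Key step: step 5

Remark: 3,4-dibromofuran, dichlorodi(propan-2-yl)silane, ethynylmagnesium bromide (THF solution), LiN(iPr)2 solution and (E)-1,2-bis(phenylsulfonyl)ethene are assumed to be purchasable.

**Step 1**
Reactants: 1 3,4-dibromofuran; 2 N,N-dimethylformamide
Product: 5 3,4-dibromofuran-2-carbaldehyde, via 2-lithio-3,4-dibromofuran 3 (not isolated), via lithium hemiaminolate adduct 4 (not isolated)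
Conditions: LiN(iPr)2 (1.05 equiv), THF, −78 °C; 2 (1.5 equiv), −78 → 0 °C; 1 M HCl
Reagents that add atoms: none
Why: Kinetic deprotonation of the furan α-position by the hindered amide base at −78 °C should outrun bromine–lithium exchange and halogen migration, and the 2-furyllithium is trapped by DMF in a Bouveault-type formylation, the aldehyde being released from the hemiaminolate on acidic work-up.

**Step 2**
Reactants: 5 3,4-dibromofuran-2-carbaldehyde
Product: 6 (3,4-dibromofuran-2-yl)methanol
Conditions: NaBH4 (0.5 equiv), MeOH, 0 °C
Reagents that add atoms: none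
Why: Borohydride 1,2-reduction of a heteroaryl aldehyde is chemoselective and should leave both C–Br bonds and the furan ring untouched.

**Step 3**
Reactants: 7 dichlorodi(propan-2-yl)silane; 8 ethynylmagnesium bromide
Product: 9 chloro(ethynyl)di(propan-2-yl)silane
Conditions: 7 (2 equiv), THF, −78 °C, slow addition of 8 (1 equiv), → rt; hexane, filtration, distillation under reduced pressure
Reagents that add atoms: none
Why: Nucleophilic substitution at silicon by an alkynyl Grignard reagent should stop at the monoalkynyl stage because the two isopropyl groups shield silicon and the dichlorosilane is kept in excess.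

**Step 4**
Reactants: 6 (3,4-dibromofuran-2-yl)methanol; 9 chloro(ethynyl)di(propan-2-yl)silane
Product: 10 [(3,4-dibromofuran-2-yl)methoxy](ethynyl)di(propan-2-yl)silane
Conditions: 9 (1.2 equiv), imidazole (2 equiv), 4-(dimethylamino)pyridine (cat.), CH2Cl2, 0 °C → rt; chromatography on Et3N-washed silica
Reagents that add atoms: none
Why: Imidazole-promoted O-silylation of a primary alcohol with a chlorosilane is routine, and the isopropyl groups should make the alkynylsilyl ether robust enough to purify.

**Step 5**
Reactants: 10 [(3,4-dibromofuran-2-yl)methoxy](ethynyl)di(propan-2-yl)silane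
Product: 12 4,5-dibromo-1,1-di(propan-2-yl)-1,3-dihydro-2,1-benzoxasilol-6-ol, via 7-oxanorbornadiene cycloadduct 11 (not isolated)
Conditions: o-xylene (0.02 M), 2,6-di-tert-butyl-4-methylphenol (5 mol %), 140–160 °C, sealed vessel; cool to 0 °C, CH3SO3H (10 mol %), 0 °C → rt
Reagents that add atoms: none
Why: Proposed new method: furan–alkyne intramolecular Diels–Alder reactions followed by acid isomerisation of the 7-oxanorbornadiene to a phenol are well known for carbon and nitrogen tethers, and thermal Diels–Alder reactions across a C–O–Si tether are known for vinylsilyl ethers of dienols, but joining a furan to an ethynylsilyl ether in this way is only an analogy to both. The tether holds the ethynyl group over the furan, the long Si–C and Si–O bonds and the two isopropyl groups ease the approach, and a concerted [4+2] addition forms C4–C5 and C1–C6 (target numbering) to give 11; the two furan bromines are expected to favour the adduct and an alkyne dienophile makes the addition practically irreversible. The six-membered carbocycle closes by the cycloaddition itself, and the five-membered oxasilole closes through the C4–C5 bond in the fused mode of a type 1 intramolecular Diels–Alder reaction. The two bridgehead centres of 11 are locked relative to each other by the oxygen bridge and are erased on aromatisation, so no stereocentre needs control. CH3SO3H then protonates the bridge oxygen, the C4–O bond ionises to a tertiary, doubly allylic cation, and loss of the single bridgehead proton at C1 gives the phenol with oxygen on C1, para to the CH2O carbon. The regiochemistry of addition is enforced by the three-atom tether, which can only deliver the silicon-bound alkyne carbon to the furan carbon bearing the CH2O arm, the sense of bridge opening follows from C4 having no hydrogen while C1 has one, and the hindered diisopropylsilyl ether is expected to tolerate a catalytic amount of anhydrous acid.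

**Step 6**
Reactants: 12 4,5-dibromo-1,1-di(propan-2-yl)-1,3-dihydro-2,1-benzoxasilol-6-ol
Product: 13 4,5,7-tribromo-1,1-di(propan-2-yl)-1,3-dihydro-2,1-benzoxasilol-6-ol
Conditions: N-bromosuccinimide (1.05 equiv), iPr2NH (10 mol %), CH2Cl2, −20 → 0 °C
Reagents that add atoms: N-bromosuccinimide, O=C1CCC(=O)N1Br
Why: Amine-catalysed electrophilic bromination of phenols with N-bromosuccinimide is ortho-selective, C7 of the benzoxasilole (C6 of the target) is the only open ring position and is ortho to the hydroxyl, the silicon-bearing carbon is meta to it and so should resist ipso attack, and the benzylic oxygen stays masked as the silyl ether.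

**Step 7**
Reactants: 13 4,5,7-tribromo-1,1-di(propan-2-yl)-1,3-dihydro-2,1-benzoxasilol-6-ol
Product: 14 2,3,6-tribromo-4-(hydroxymethyl)phenol
Conditions: Bu4NF·3H2O (4 equiv), DMF, 60 °C
Reagents that add atoms: none
Why: Fluoride-promoted protodesilylation of an aryl alkoxysilane, the usual way to excise a silicon tether, should proceed because fluoride adds readily to the strained five-ring silicon, opens the Si–O bond, and the electron-poor aryl group leaves the fluorosilicate with ipso-protonation by water.

**Compound list**

1 | 3,4-dibromofuran | Brc1cocc1Br | starting material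
2 | N,N-dimethylformamide | CN(C)C=O | starting material
3 | 2-lithio-3,4-dibromofuran | [Li]c1occ(Br)c1Br | intermediate (not isolated)
4 | lithium (3,4-dibromofuran-2-yl)(dimethylamino)methanolate | [Li]OC(N(C)C)c1occ(Br)c1Br | intermediate (not isolated)
5 | 3,4-dibromofuran-2-carbaldehyde | O=Cc1occ(Br)c1Br | intermediate
6 | (3,4-dibromofuran-2-yl)methanol | OCc1occ(Br)c1Br | intermediate
7 | dichlorodi(propan-2-yl)silane | CC(C)[Si](Cl)(Cl)C(C)C | starting material
8 | ethynylmagnesium bromide | C#C[Mg]Br | starting material
9 | chloro(ethynyl)di(propan-2-yl)silane | C#C[Si](Cl)(C(C)C)C(C)C | intermediate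
10 | [(3,4-dibromofuran-2-yl)methoxy](ethynyl)di(propan-2-yl)silane | C#C[Si](OCc1occ(Br)c1Br)(C(C)C)C(C)C | intermediate
11 | 4,5-dibromo-1,1-di(propan-2-yl)-3,6-dihydro-1H-3a,6-epoxy-2,1-benzoxasilole (7-oxanorbornadiene cycloadduct; bridgeheads C3a and C6, double bonds C4=C5 and C7=C7a; racemic, relative configuration fixed by the bridge) | C12OC3(CO[Si](C(C)C)(C(C)C)C3=C1)C(Br)=C2Br | intermediate (not isolated)
12 | 4,5-dibromo-1,1-di(propan-2-yl)-1,3-dihydro-2,1-benzoxasilol-6-ol | Oc1cc2c(c(Br)c1Br)CO[Si]2(C(C)C)C(C)C | intermediate
13 | 4,5,7-tribromo-1,1-di(propan-2-yl)-1,3-dihydro-2,1-benzoxasilol-6-ol | Oc1c(Br)c2c(c(Br)c1Br)CO[Si]2(C(C)C)C(C)C | intermediate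
14 | 2,3,6-tribromo-4-(hydroxymethyl)phenol | OCc1cc(Br)c(O)c(Br)c1Br | target

**Step count**

Total: 7 steps. Longest linear sequence: 6 steps (1, 2, 4, 5, 6, 7 from 3,4-dibromofuran); step 3 is a one-step side branch.

**Steps most likely to fail**

1. Step 5 (the step resting on a proposed method). The unactivated ethynylsilane may add only at temperatures where the furfuryl silyl ether decomposes, or the acid may cleave the Si–O bond or ionise the benzylic C–O bond instead of opening the oxygen bridge. The fallback uses known intermolecular chemistry with an acetylene equivalent; it sets out from 6 and returns to the route at 14. Alcohol 6 would be protected (tBuPh2SiCl, imidazole, DMF) as tert-butyl[(3,4-dibromofuran-2-yl)methoxy]diphenylsilane F1. Heating F1 with (E)-1,2-bis(phenylsulfonyl)ethene in toluene should give the Diels–Alder adduct tert-butyl{[2,3-dibromo-5,6-bis(phenylsulfonyl)-7-oxabicyclo[2.2.1]hept-2-en-1-yl]methoxy}diphenylsilane F2, whose diastereomer mixture is of no consequence. Reductive elimination of both sulfonyl groups with Na(Hg) and NaH2PO4 in MeOH/THF at −20 °C should give tert-butyl[(2,3-dibromo-7-oxabicyclo[2.2.1]hepta-2,5-dien-1-yl)methoxy]diphenylsilane F3. Catalytic CH3SO3H in CH2Cl2 should isomerise F3, by the same tertiary-cation bridge opening, to 2,3-dibromo-4-({[tert-butyl(diphenyl)silyl]oxy}methyl)phenol F4. Bromination with N-bromosuccinimide and catalytic iPr2NH should then give 2,3,6-tribromo-4-({[tert-butyl(diphenyl)silyl]oxy}methyl)phenol F5, and Bu4NF in THF removes the silyl ether to deliver 14.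

2. Step 7. The ortho-bromoaryl fluorosilicate may lose bromide (aryne formation) in competition with ipso-protonation, and on prolonged heating the tribromophenoxide may expel hydroxide to a quinone methide and oligomerise. The fallback reverses the order of the last two operations so that silicon leaves a carbon with no neighbouring bromine; it sets out from 12 and returns at 14. Treating 12 with Bu4NF·3H2O in DMF should give 2,3-dibromo-4-(hydroxymethyl)phenol F6, which is then brominated at its only free ortho position with N-bromosuccinimide and catalytic iPr2NH in CH2Cl2 at low temperature to give 14.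

3. Step 3. The Grignard reagent may substitute twice, or its dimagnesium component may bridge two silanes, and the moisture-sensitive chlorosilane may hydrolyse or co-distil with by-products. The fallback builds the silicon–oxygen bond first; it sets out from 6 and 7 and returns at 10. Alcohol 6 is added slowly to an excess of 7 (imidazole, CH2Cl2, −78 → 0 °C) to give chloro[(3,4-dibromofuran-2-yl)methoxy]di(propan-2-yl)silane F7. After removal of excess 7 under vacuum, 8 in THF at −78 °C displaces the remaining chloride to give 10, a sequential substitution of the kind used for unsymmetrical dialkoxysilanes.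

**Further compounds**

F1 | step 5 | tert-butyl[(3,4-dibromofuran-2-yl)methoxy]diphenylsilane | CC(C)(C)[Si](OCc1occ(Br)c1Br)(c1ccccc1)c1ccccc1
F2 | step 5 | tert-butyl{[2,3-dibromo-5,6-bis(phenylsulfonyl)-7-oxabicyclo[2.2.1]hept-2-en-1-yl]methoxy}diphenylsilane (racemic, trans-bis-sulfone diastereomer mixture) | CC(C)(C)[Si](OCC12OC(C(Br)=C1Br)C(S(=O)(=O)c1ccccc1)C2S(=O)(=O)c1ccccc1)(c1ccccc1)c1ccccc1
F3 | step 5 | tert-butyl[(2,3-dibromo-7-oxabicyclo[2.2.1]hepta-2,5-dien-1-yl)methoxy]diphenylsilane (racemic) | CC(C)(C)[Si](OCC12OC(C=C1)C(Br)=C2Br)(c1ccccc1)c1ccccc1
F4 | step 5 | 2,3-dibromo-4-({[tert-butyl(diphenyl)silyl]oxy}methyl)phenol | CC(C)(C)[Si](OCc1ccc(O)c(Br)c1Br)(c1ccccc1)c1ccccc1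
F5 | step 5 | 2,3,6-tribromo-4-({[tert-butyl(diphenyl)silyl]oxy}methyl)phenol | CC(C)(C)[Si](OCc1cc(Br)c(O)c(Br)c1Br)(c1ccccc1)c1ccccc1
F6 | step 7 | 2,3-dibromo-4-(hydroxymethyl)phenol | OCc1ccc(O)c(Br)c1Br
F7 | step 3 | chloro[(3,4-dibromofuran-2-yl)methoxy]di(propan-2-yl)silane | CC(C)[Si](Cl)(OCc1occ(Br)c1Br)C(C)C
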